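**Retrosynthetic overview**
1. Militarinone A ⇒ Horner–Wadsworth–Emmons union (C2=C3 of the side chain) of the fully unmasked pyridone β-ketophosphonate 28 with dienal 13.
2. 28 ⇒ 2,4-dimethoxypyridine 26 by N-oxidation and hydroxide SNAr of both methyl ethers, done before any triene is present.
3. cis-1,4-Diol of 26 ⇒ hydrogenation of bicyclic endoperoxide 25 ⇐ [4+2] cycloaddition of singlet oxygen to aryl-cyclohexa-1,3-diene 24 (key step).
4. 24 ⇒ 5-bromo-2,4-dimethoxypyridine + cyclohex-2-en-1-one (addition/dehydration), then C3 metalation, acetylation and C-phosphinylation.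
5. 13 ⇒ two Wittig homologations of a (2R,4R)-2,4-dimethylhexanoate whose two methyl stereocentres both come from tert-butyl (R)-lactate by invertive triflate–Grignard couplings. Ring order: pyridine and carbocycle are bought; the only ring formed is the 2,3-dioxabicyclo[2.2.2]octene (step 11), opened again in step 12.

Assumption: "cis" for the cyclohexane means the two hydroxyls on the same face (pyridyl and 4-OH trans), as encoded in the SMILES; compounds 1, 9, 12, 14 and 19 are taken as catalogue items.

**Side chain**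

Step 1
Reactants: 1 tert-butyl (2R)-2-hydroxypropanoate
Product: 2 tert-butyl (2R)-2-{[(trifluoromethyl)sulfonyl]oxy}propanoate
Conditions: Tf2O, 2,6-lutidine, CH2Cl2, −78 → 0 °C
Reagents that add atoms: trifluoromethanesulfonic anhydride, O=S(=O)(OS(=O)(=O)C(F)(F)F)C(F)(F)F
Why: O-sulfonylation (triflation) of the secondary alcohol does not touch the C–O stereocentre, so the bought (R) configuration is retained.

Step 2
Reactants: 2 tert-butyl (2R)-2-{[(trifluoromethyl)sulfonyl]oxy}propanoate; 3 ethylmagnesium chloride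
Product: 4 tert-butyl (2R)-2-methylbutanoate
Conditions: ZnCl2 (5 mol %), THF, 0 °C, slow addition of 3
Reagents that add atoms: none
Why: ZnCl2-catalysed sp3–sp3 cross-coupling in which the triorganozincate displaces the α-triflate by SN2 with inversion; the descriptor stays R only because ethyl now ranks below the ester, and this centre becomes C10.

Step 3
Reactants: 4 tert-butyl (2R)-2-methylbutanoate
Product: 5 (2R)-2-methylbutan-1-ol
Conditions: LiAlH4, Et2O, 0 °C → rt; aqueous work-up; distil
Reagents that add atoms: none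
Why: Hydride reduction of the ester to the primary alcohol; the α-stereocentre is not deprotonated by the hydride and is carried through.

Step 4
Reactants: 5 (2R)-2-methylbutan-1-ol
Product: 6 (2R)-1-chloro-2-methylbutane
Conditions: SOCl2, pyridine, 0 °C → reflux; distil
Reagents that add atoms: thionyl chloride, ClS(Cl)=O
Why: Chlorodehydroxylation through the chlorosulfite at the primary carbon; the β-stereocentre is not involved.

Step 5
Reactants: 6 (2R)-1-chloro-2-methylbutane; 2 tert-butyl (2R)-2-{[(trifluoromethyl)sulfonyl]oxy}propanoate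
Product: 8 tert-butyl (2R,4R)-2,4-dimethylhexanoate, via Grignard reagent 7 (not isolated)
Conditions: Mg, THF, reflux; then add to 2, ZnCl2 (5 mol %), THF, 0 °C
Reagents that add atoms: none
Why: Grignard formation followed by a second ZnCl2-catalysed invertive SN2 coupling at the lactate carbon sets C2 (future C8) as R next to the carried-through C4 centre, giving the syn-2,4-dimethyl array purely from the chiral pool.

Step 6
Reactants: 8 tert-butyl (2R,4R)-2,4-dimethylhexanoate; 9 2-(triphenylphosphoranylidene)propanal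
Product: 11 (2E,4R,6R)-2,4,6-trimethyloct-2-enal, via aldehyde 10 (not isolated)
Conditions: i-Bu2AlH, CH2Cl2, −78 °C; aq. potassium sodium tartrate; crude aldehyde, 9, toluene, 90 °C
Reagents that add atoms: none
Why: Half-reduction of the tert-butyl ester (stable aluminium hemiacetal) and Wittig olefination with the stabilised ylide give the E-trisubstituted enal; the salt-free neutral conditions do not epimerise the α-centre.

Step 7
Reactants: 11 (2E,4R,6R)-2,4,6-trimethyloct-2-enal; 12 (triphenylphosphoranylidene)acetaldehyde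
Product: 13 (2E,4E,6R,8R)-4,6,8-trimethyldeca-2,4-dienal
Conditions: toluene, 80 °C
Reagents that add atoms: none
Why: E-selective Wittig two-carbon homologation with a stabilised formyl ylide; no stereocentre is touched.

**Core**

Step 8
Reactants: 14 5-bromo-2,4-dimethoxypyridine; 15 cyclohex-2-en-1-one
Product: 18 5-(cyclohexa-1,3-dien-1-yl)-2,4-dimethoxypyridine, via aryllithium 16 (not isolated), via allylic alcohol 17 (not isolated)
Conditions: n-BuLi, THF, −78 °C; 15, −78 °C; H2O quench; crude, pyridinium p-toluenesulfonate (cat.), toluene, 40 °C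
Reagents that add atoms: none
Why: Bromine–lithium exchange, 1,2-addition to the enone and acid-catalysed E1 dehydration through the aryl-stabilised allyl cation give the thermodynamically favoured linearly conjugated 1-aryl-1,3-diene.

Step 9
Reactants: 18 5-(cyclohexa-1,3-dien-1-yl)-2,4-dimethoxypyridine; 19 N-methoxy-N-methylacetamide
Product: 21 1-[5-(cyclohexa-1,3-dien-1-yl)-2,4-dimethoxypyridin-3-yl]ethan-1-one, via aryllithium 20 (not isolated)
Conditions: lithium 2,2,6,6-tetramethylpiperidide (LiTMP), THF, −78 → −40 °C; 19, −78 → 0 °C; aq. work-up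
Reagents that add atoms: none
Why: Directed ortho-metalation at C3, flanked by both methoxy groups, with a non-nucleophilic amide base that spares the diene, then Weinreb-amide acylation (stable chelate, no over-addition).

Step 10
Reactants: 21 1-[5-(cyclohexa-1,3-dien-1-yl)-2,4-dimethoxypyridin-3-yl]ethan-1-one
Product: 24 diethyl {2-[5-(cyclohexa-1,3-dien-1-yl)-2,4-dimethoxypyridin-3-yl]-2-oxoethyl}phosphonate, via lithium enolate 22 (not isolated), via phosphonite 23 (not isolated)
Conditions: LiN(i-Pr)2, THF, −78 °C; ClP(OEt)2, −78 °C → rt; 30 % H2O2, 0 °C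
Reagents that add atoms: diethyl chlorophosphite, ClP(OCC)OCC; hydrogen peroxide, OO
Why: C-phosphinylation of the methyl-ketone enolate with a soft trivalent phosphorus chloride (C–P rather than O–P bond), then oxidation at phosphorus to the β-ketophosphonate.

Step 11
Reactants: 24 diethyl {2-[5-(cyclohexa-1,3-dien-1-yl)-2,4-dimethoxypyridin-3-yl]-2-oxoethyl}phosphonate
Product: 25 diethyl {2-[5-(2,3-dioxabicyclo[2.2.2]oct-5-en-1-yl)-2,4-dimethoxypyridin-3-yl]-2-oxoethyl}phosphonate (racemic)
Conditions: O2, meso-tetraphenylporphyrin (cat.), visible light, CH2Cl2, −20 °C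
Reagents that add atoms: dioxygen (as singlet oxygen), O=O
Why: [4+2] cycloaddition of singlet oxygen to the ring-locked s-cis diene forms both C–O bonds suprafacially on one face, so the two oxygens are cis by construction; the bicycle is racemic but becomes achiral once opened.

Step 12
Reactants: 25 diethyl {2-[5-(2,3-dioxabicyclo[2.2.2]oct-5-en-1-yl)-2,4-dimethoxypyridin-3-yl]-2-oxoethyl}phosphonate
Product: 26 diethyl {2-[5-(cis-1,4-dihydroxycyclohexyl)-2,4-dimethoxypyridin-3-yl]-2-oxoethyl}phosphonate
Conditions: H2 (1 atm), Pd/C, EtOAc, rt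
Reagents that add atoms: none
Why: Catalytic hydrogenation cleaves the O–O bond and saturates the C=C bond without breaking either C–O bond, so the cis relationship fixed in the cycloaddition is delivered as the cis-1,4-diol (as in ascaridole to cis-terpin).

Step 13
Reactants: 26 diethyl {2-[5-(cis-1,4-dihydroxycyclohexyl)-2,4-dimethoxypyridin-3-yl]-2-oxoethyl}phosphonate
Product: 28 diethyl {2-[1,4-dihydroxy-5-(cis-1,4-dihydroxycyclohexyl)-2-oxo-1,2-dihydropyridin-3-yl]-2-oxoethyl}phosphonate, via N-oxide 27 (not isolated)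
Conditions: mCPBA, CH2Cl2, 0 °C → rt; evaporate; 2 M NaOH, 1,4-dioxane, 60 °C; 1 M HCl to pH 3
Reagents that add atoms: 3-chloroperbenzoic acid, OOC(=O)c1cccc(Cl)c1; sodium hydroxide, [Na+].[OH-]
Why: Peracid N-oxidation of the 2-alkoxypyridine, after which the N-oxide and the 3-acyl group activate C2 and C4 for nucleophilic aromatic substitution by hydroxide, unveiling the 1,4-dihydroxy-2-pyridone under base so the tertiary alcohol is not exposed to acid.

**Union**

Step 14
Reactants: 28 diethyl {2-[1,4-dihydroxy-5-(cis-1,4-dihydroxycyclohexyl)-2-oxo-1,2-dihydropyridin-3-yl]-2-oxoethyl}phosphonate; 13 (2E,4E,6R,8R)-4,6,8-trimethyldeca-2,4-dienal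
Product: 30 militarinone A, via tripotassium salt 29 (not isolated)
Conditions: KOtBu (4.5 equiv), THF–DMF, 0 °C; 13, 0 °C → rt; 1 M HCl to pH 3–4
Reagents that add atoms: none
Why: Horner–Wadsworth–Emmons olefination of the phosphonate polyanion (as used for acyl-tetramic acid phosphonates) forms the C2=C3 E-alkene directly on the unprotected pyridone; the stereocentres are remote and untouched.

**Compound list**
1 | tert-butyl (2R)-2-hydroxypropanoate (tert-butyl D-lactate) | C[C@@H](O)C(=O)OC(C)(C)C | starting material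
2 | tert-butyl (2R)-2-{[(trifluoromethyl)sulfonyl]oxy}propanoate | C[C@@H](OS(=O)(=O)C(F)(F)F)C(=O)OC(C)(C)C | intermediate
3 | ethylmagnesium chloride | CC[Mg]Cl | starting material
4 | tert-butyl (2R)-2-methylbutanoate | CC[C@@H](C)C(=O)OC(C)(C)C | intermediate
5 | (2R)-2-methylbutan-1-ol | CC[C@@H](C)CO | intermediate
6 | (2R)-1-chloro-2-methylbutane | CC[C@@H](C)CCl | intermediate
7 | [(2R)-2-methylbutyl]magnesium chloride (formed in the flask) | CC[C@@H](C)C[Mg]Cl | intermediate
8 | tert-butyl (2R,4R)-2,4-dimethylhexanoate | CC[C@@H](C)C[C@@H](C)C(=O)OC(C)(C)C | intermediate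
9 | 2-(triphenylphosphoranylidene)propanal | CC(C=O)=P(c1ccccc1)(c1ccccc1)c1ccccc1 | starting material
10 | (2R,4R)-2,4-dimethylhexanal (formed in the flask) | CC[C@@H](C)C[C@@H](C)C=O | intermediate
11 | (2E,4R,6R)-2,4,6-trimethyloct-2-enal | CC[C@@H](C)C[C@@H](C)/C=C(C)/C=O | intermediate
12 | (triphenylphosphoranylidene)acetaldehyde | O=CC=P(c1ccccc1)(c1ccccc1)c1ccccc1 | starting material
13 | (2E,4E,6R,8R)-4,6,8-trimethyldeca-2,4-dienal | CC[C@@H](C)C[C@@H](C)/C=C(C)/C=C/C=O | intermediate
14 | 5-bromo-2,4-dimethoxypyridine | COc1ncc(Br)c(OC)c1 | starting material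
15 | cyclohex-2-en-1-one | O=C1C=CCCC1 | starting material
16 | (4,6-dimethoxypyridin-3-yl)lithium (formed in the flask) | COc1ncc([Li])c(OC)c1 | intermediate
17 | 1-(4,6-dimethoxypyridin-3-yl)cyclohex-2-en-1-ol (racemic; formed in the flask) | COc1ncc(C2(O)C=CCCC2)c(OC)c1 | intermediate
18 | 5-(cyclohexa-1,3-dien-1-yl)-2,4-dimethoxypyridine | COc1ncc(C2=CC=CCC2)c(OC)c1 | intermediate
19 | N-methoxy-N-methylacetamide | CC(=O)N(C)OC | starting material
20 | [5-(cyclohexa-1,3-dien-1-yl)-2,4-dimethoxypyridin-3-yl]lithium (formed in the flask) | COc1ncc(C2=CC=CCC2)c(OC)c1[Li] | intermediate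
21 | 1-[5-(cyclohexa-1,3-dien-1-yl)-2,4-dimethoxypyridin-3-yl]ethan-1-one | COc1ncc(C2=CC=CCC2)c(OC)c1C(C)=O | intermediate
22 | lithium 1-[5-(cyclohexa-1,3-dien-1-yl)-2,4-dimethoxypyridin-3-yl]ethen-1-olate (formed in the flask) | COc1ncc(C2=CC=CCC2)c(OC)c1C(=C)O[Li] | intermediate
23 | diethyl {2-[5-(cyclohexa-1,3-dien-1-yl)-2,4-dimethoxypyridin-3-yl]-2-oxoethyl}phosphonite (formed in the flask) | COc1ncc(C2=CC=CCC2)c(OC)c1C(=O)CP(OCC)OCC | intermediate
24 | diethyl {2-[5-(cyclohexa-1,3-dien-1-yl)-2,4-dimethoxypyridin-3-yl]-2-oxoethyl}phosphonate | COc1ncc(C2=CC=CCC2)c(OC)c1C(=O)CP(=O)(OCC)OCC | intermediate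
25 | diethyl {2-[5-(2,3-dioxabicyclo[2.2.2]oct-5-en-1-yl)-2,4-dimethoxypyridin-3-yl]-2-oxoethyl}phosphonate (racemic; one enantiomer drawn) | COc1ncc([C@]23OO[C@H](C=C2)CC3)c(OC)c1C(=O)CP(=O)(OCC)OCC | intermediate
26 | diethyl {2-[5-(cis-1,4-dihydroxycyclohexyl)-2,4-dimethoxypyridin-3-yl]-2-oxoethyl}phosphonate | COc1ncc([C@]2(O)CC[C@@H](O)CC2)c(OC)c1C(=O)CP(=O)(OCC)OCC | intermediate
27 | 3-[(diethoxyphosphoryl)acetyl]-5-(cis-1,4-dihydroxycyclohexyl)-2,4-dimethoxypyridine 1-oxide (formed in the flask) | COc1c(C(=O)CP(=O)(OCC)OCC)c(OC)c([C@]2(O)CC[C@@H](O)CC2)c[n+]1[O-] | intermediate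
28 | diethyl {2-[1,4-dihydroxy-5-(cis-1,4-dihydroxycyclohexyl)-2-oxo-1,2-dihydropyridin-3-yl]-2-oxoethyl}phosphonate | CCOP(=O)(OCC)CC(=O)c1c(O)c([C@]2(O)CC[C@@H](O)CC2)cn(O)c1=O | intermediate
29 | tripotassium salt of 28 (1-oxide, 4-oxide, phosphonate carbanion; formed in the flask) | CCOP(=O)(OCC)[CH-]C(=O)c1c([O-])c([C@]2(O)CC[C@@H](O)CC2)cn([O-])c1=O.[K+].[K+].[K+] | intermediate
30 | militarinone A | CC[C@@H](C)C[C@@H](C)/C=C(C)/C=C/C=C/C(=O)c1c(O)c([C@]2(O)CC[C@@H](O)CC2)cn(O)c1=O | target

**Step count**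
Total: 14 steps. Longest linear sequence: 8 steps (1–7, then 14); the core branch (8–14) is 7 steps.

**Three steps most likely to fail**

Step 14 (polyanion olefination). Three acidic sites must be deprotonated before the carbanion forms, so solubility and slow reaction are likely, and prolonged exposure of dienal 13 to KOtBu could epimerise C6 of 13 (ε to the aldehyde). The fallback sets out from 28 and comes back at 30. All four hydroxyls of 28 are capped with N-(trimethylsilyl)imidazole in CH2Cl2 to give the neutral, THF-soluble tetrakis(trimethylsilyl) ether F5. A single equivalent of LiN(SiMe3)2 (THF, −78 → 0 °C) then makes only the phosphonate carbanion, which is olefinated with 13 to the silylated trienone F6. Citric acid in MeOH removes the silyl groups to give 30.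

Step 13 (N-oxidation and hydroxide SNAr). The ring nitrogen is flanked by an alkoxy group and deactivated by the 3-acyl group, and displacement of the 4-methoxy group may need forcing while the β-ketophosphonate is exposed to hot hydroxide. The fallback sets out from 26 and comes back at 28. Both methyl ethers of 26 are cleaved by SN2 attack of NaSEt on the methyl carbons (DMF, 100 °C) to give the N–H pyridone F3. This is persilylated (hexamethyldisilazane, cat. Me3SiCl) to the 2,4-bis(trimethylsilyloxy)pyridine F4. Electrophilic N-hydroxylation of F4 with MoO5·pyridine·HMPA (CH2Cl2, rt) and aqueous EDTA work-up give 28.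

Step 8 (telescoped addition/dehydration). The allyl cation can also lose a proton to give the cross-conjugated 2-aryl diene, and the electron-rich diene can aromatise or oligomerise under acid. The fallback sets out from aryllithium 16 and enone 15 and comes back at 18. 16 is transmetalated with ZnCl2 to (4,6-dimethoxypyridin-3-yl)zinc chloride F1. 15 is converted with Tf2O and 2,6-di-tert-butyl-4-methylpyridine into the thermodynamic dienol triflate cyclohexa-1,3-dien-1-yl trifluoromethanesulfonate F2. Negishi coupling of F1 with F2 under Pd(PPh3)4 (THF, rt) gives 18 with the aryl group fixed on the diene terminus and no acid or carbocation involved.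

**Further compounds**
F1 | step 8 | (4,6-dimethoxypyridin-3-yl)zinc chloride | COc1ncc([Zn]Cl)c(OC)c1
F2 | step 8 | cyclohexa-1,3-dien-1-yl trifluoromethanesulfonate | O=S(=O)(OC1=CC=CCC1)C(F)(F)F
F3 | step 13 | diethyl {2-[5-(cis-1,4-dihydroxycyclohexyl)-4-hydroxy-2-oxo-1,2-dihydropyridin-3-yl]-2-oxoethyl}phosphonate | CCOP(=O)(OCC)CC(=O)c1c(O)c([C@]2(O)CC[C@@H](O)CC2)c[nH]c1=O
F4 | step 13 | diethyl {2-[2,4-bis(trimethylsilyloxy)-5-(cis-1,4-bis(trimethylsilyloxy)cyclohexyl)pyridin-3-yl]-2-oxoethyl}phosphonate | CCOP(=O)(OCC)CC(=O)c1c(O[Si](C)(C)C)c([C@]2(O[Si](C)(C)C)CC[C@@H](O[Si](C)(C)C)CC2)cnc1O[Si](C)(C)C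
F5 | step 14 | diethyl {2-[1,4-bis(trimethylsilyloxy)-5-(cis-1,4-bis(trimethylsilyloxy)cyclohexyl)-2-oxo-1,2-dihydropyridin-3-yl]-2-oxoethyl}phosphonate | CCOP(=O)(OCC)CC(=O)c1c(O[Si](C)(C)C)c([C@]2(O[Si](C)(C)C)CC[C@@H](O[Si](C)(C)C)CC2)cn(O[Si](C)(C)C)c1=O
F6 | step 14 | tetrakis(trimethylsilyl) ether of militarinone A | CC[C@@H](C)C[C@@H](C)/C=C(C)/C=C/C=C/C(=O)c1c(O[Si](C)(C)C)c([C@]2(O[Si](C)(C)C)CC[C@@H](O[Si](C)(C)C)CC2)cn(O[Si](C)(C)C)c1=O
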